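A second adduct tempts me to let L climb with the square of the charge of X, but two runs this close to their scatter must be asked first. Q is the substrate, X the reagent, E the mono adduct and L the bis adduct.

common to all: Q 0.71 M
- teal: X 0.29 M; run made earlier
- red: X 0.76 M; run made earlier
- dawn: X 0.355 M; time 80 min
- dusk: X 0.710 M; time 80 min
- spring: X 1.06 M; time 80 min

- teal (time / min: L / %, E / %): 4.00: 0, 1; 12.0: 2, 2; 25.0: 2, 4; 30.0: 2, 7; 50.0: 3, 7; 60.0: 0, 10; 80.0: 1, 10
- red (time / min: L / %, E / %): 6.00: 0, 8; 10.0: 0, 9; 15.0: 3, 10; 25.0: 2, 14; 30.0: 3, 15; 50.0: 3, 19; 80.0: 3, 23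

(standard deviation of a reading: 2 percentage points)

- L at the end, in percent of the Q charged, for each flask in turn (dawn, dusk, spring)

- the numbers in the tables scatter by 2 percentage points (one standard deviation)
- a reading or a percentage of E counts all its forms, free or not

Does L follow the charge of X or its square? Over the last 3 readings L averages 1.33% in teal and 3.00% in red, a ratio of 2.26. The charges differ by 2.62, and the square of that is 6.87. The ratio leans to the first power, though each mean carries 1.2 percentage points, so this is a leaning and no proof.

I therefore carry the L yield per molar of X charged, at the end of the run, pooled over both runs: 0.0413 M⁻¹.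

How much of the X do E and L take? E at the end reads 0.314 M⁻¹ per molar of X. Putting that first answer back, my proportional reckoning gives E and L together 28.2% of the X charged in each flask, with Q the same throughout. That equal share is built into the reckoning and counts E and L and nothing else, so it is no test of the X left. I assume that the charge stays a measure of X, and on that assumption I reckon L at 1.47%, 2.93% and 4.37%.

The forecast says 1.2%, 3% and 5.5%, and adds “The spring value is an extrapolation”. My spring figure is lower than its figure.

The flasks give 2.14%, 5.06% and 8.49%.

    Q + X ⇌ E (K = 2.30 M⁻¹, k = 0.0150 M⁻¹ min⁻¹)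
    Q + X → G (k = 0.0180 M⁻¹ min⁻¹)
    X + E → L (k = 0.0530 M⁻¹ min⁻¹)
    X + G → L (k = 4.20 × 10⁻⁴ M⁻¹ min⁻¹)
    J ⇌ E, rate k5*(cs5 - [E]) while solid is left; crystals form when [E] > cs5 (solubility = 21.0 mM, k = 5.10 min⁻¹)
    Q + E → Z (k = 0.0150 M⁻¹ min⁻¹)

In dusk E counts 21.4%, of which the crystals J are 18.4%, which leaves 3 points dissolved. In spring the same subtraction, 26.3% less 23.3%, leaves 3 points. The yield per molar in dusk is 0.0713 M⁻¹, higher than the 0.0413 M⁻¹ I carried. Put on the spring charge, it gives 7.55% of L, where spring stands at 8.49%.

The earlier runs and the new flask were generated by integration for substances that don't exist, noise included.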